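The numbers in the tables come from a simulation from invented constants.

Start from the unit per molar per day: a loss of G that runs through Q, divided by the Q present, must come out in it. You stir X with Q in closed flasks, and G, one of the mono adducts, is read in percent of the X charged.

| setting | Monday's | Wednesday's | beta | alpha | zeta | epsilon | gamma |
|---|---|---|---|---|---|---|---|
| X | 0.40 M | 0.40 M | 0.40 M | 0.40 M | 0.40 M | 0.40 M | 0.40 M |
| Q | 0.30 M | 1.9 M | 0.250 M | 0.400 M | 0.500 M | 0.800 M | 1.20 M |
| remark | run made earlier | run made earlier |  |  |  |  |  |
| time |  |  | 8.0 d | 8.0 d | 8.0 d | 8.0 d | 8.0 d |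

- Monday's (time / d: G / %): 1.04: 16.0; 2.50: 14.1; 3.00: 12.6; 5.00: 9.7; 6.00: 8.7
- Wednesday's (time / d: G / %): 1.04: 35.5; 2.50: 24.9; 3.00: 19.9; 5.00: 16.5; 6.00: 10.6

(each reading ± 1 percentage point)

- in percentages every species weighs as the X in it: one Z counts as two
- steps that have been proposed: X + Q -> G + L; Q + G -> D + L; X + Q -> J + L; Q + J -> D + L; X + G -> Z
- "hardly changes" means that all values lie within two and a half points (for a concentration: within two and a half percent of the largest)

- amount of G at the end, in percent of the X charged for beta, alpha, zeta, epsilon, gamma, in this order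
- the course of these numbers from the first flask to the last (falls all the way / rises, then falls / falls, then rises / hardly changes / rises all the way)

Now the oddity. Read from the first and last readings, G falls on Wednesday by 0.244 d⁻¹, and on Monday by 0.123 d⁻¹. That is half the Wednesday fall, with 0.30 M of Q against 1.9 M.

To clear this up, take Wednesday first. Q stands in excess there, so the fall is pseudo-first-order. Dividing it by the charged Q gives the loss constant of G to Q, 0.128 M⁻¹ d⁻¹, a reading that carries the scatter of the readings. On Monday even the full charge of Q gives 0.0385 d⁻¹, less than the fall that was read. So G has a second partner on Monday, and among the proposed steps that is X + G -> Z, with less Q charged than X.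

Control therefore changes hands as Q rises. I expect leftover X to cut G while Q is short, and Q to cut it once Q is in surplus. By this constant, Q held at 0.676 M for 8.0 d takes half of G, and I call that concentration my crossing. So I commit to a row that rises, then falls, turning between 0.40 M and my crossing.

The forecast gives 6 %, 12 %, 16 %, 18 %, 15 %, hence rises, then falls, on the ground that “Leftover X must therefore be eating G to give Z”. Its top stands at 0.800 M, above my crossing.

The flasks give 4.29 %, 17.9 %, 22.3 %, 22.5 %, 16.7 %, so the course is rises, then falls, turning at 0.63 M.

    X + Q → G + L (k = 0.0862 M⁻¹ h⁻¹)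
    Q + G → D + L (k = 0.00660 M⁻¹ h⁻¹)
    X + Q → J + L (k = 0.0951 M⁻¹ h⁻¹)
    Q + J → D + L (k = 0.00635 M⁻¹ h⁻¹)
    X + G → Z (k = 0.116 M⁻¹ h⁻¹)

In beta the loss constant gives G a half-life against Q of 21.6 d at the charged Q, yet G goes from 8.20 % to 4.29 % between 4.00 d and 8.00 d, with X at 22.7 % and then 15.4 %. In gamma X stands at 0 % by 4.00 d, and over the next stretch to 8.00 d the same constant, at the mean Q, keeps 71.5 % of G, while the flask keeps 66.2 %.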